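Target ⇐ 7,9-trans diol by two esterifications (C9 isovalerate, then C7 angelate) ⇐ 7-hydroxy-9-ketone by hydroxyl-directed anti reduction ⇐ its 4-methoxybenzyl ether.
Feature used: in the seven-membered ring (C5–C6–C7–C8–C9–C10, closed through the cyclobutane) the bond C6–C7 joins the quaternary gem-dimethyl carbon C6 to the oxygen-bearing C7, which is β to the C9 oxygen. This is the bond a tertiary radical leaves on adding to a β-alkoxy enone, so the ring is closed by hydrogen-atom transfer to a C5=C6 isopropylidene group and 7-endo addition to C7.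
The bicyclic precursor comes from a cyclobutanone (Wittig at C5, both carbinols oxidised, 4-methoxybenzyl alcohol added to the ynone). The cyclobutanone comes from an acyclic dienoic acid by intramolecular vinylketene–alkene [2+2], which makes the cyclobutane C4–C5–C11–C10 and the six-membered ring C1–C2–C3–C4–C10–C11 together.
The acid comes from methyl 3-methylbut-2-enoate, 3-methylbut-2-enal and (triisopropylsilyl)acetylene. The C1 oxygen is brought in by an asymmetric vinylogous aldol, and through 1,3-allylic strain in the cycloaddition its configuration fixes C4, C10 and C11, so no allylic oxidation beside the cyclobutanone is needed.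
Ring order: four- and six-membered rings together (step 8), seven-membered ring last (step 13).

Key step: step 13

Remark: atom labels C1–C11 are those of the target skeleton (C1 ketone, C2=C3, cyclobutane C4–C5–C11–C10, C6 gem-dimethyl, C7 O-angelate, C9 O-isovalerate, C10 quaternary methyl carbon).
Remark: the carbinol carbon made in step 5 (the future C9) is formed without control and is oxidised in step 11; the compounds in between are carried as mixtures of the two epimers at this one centre, which is left undefined in their SMILES.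

Step 1
Reactants: 1 methyl 3-methylbut-2-enoate
Product: 3 tert-butyl[(1-methoxy-3-methylbuta-1,3-dien-1-yl)oxy]dimethylsilane (E/Z mixture at the ketene acetal), via lithium dienolate 2 (not isolated)
Conditions: LiN(i-Pr)2, THF, −78 °C; TBSCl, DMPU, −78 °C to rt; distillation
Reagents that add atoms: tert-butyldimethylsilyl chloride, CC(C)(C)[Si](C)(C)Cl
Why: Kinetic γ-deprotonation of the enoate and O-silylation of the extended enolate (silyl ketene acetal formation) should give the dienol ether needed as a vinylogous Mukaiyama donor, the geometry of its ketene acetal being of no consequence.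

Step 2
Reactants: 3 silyl dienol ether; 4 3-methylbut-2-enal
Product: 5 methyl (2E,5S)-5-hydroxy-3,7-dimethylocta-2,6-dienoate
Conditions: SiCl4, chiral 1,1′-binaphthyl-2,2′-diamine-derived bisphosphoramide (5 mol %, the enantiomer that gives 5S), i-Pr2NEt (10 mol %), CH2Cl2, −78 °C; aq. NaHCO3
Reagents that add atoms: none
Why: A catalytic enantioselective vinylogous Mukaiyama aldol addition (SiCl4 activated by the chiral Lewis base) should join only the γ-carbon of 3 to the aldehyde of 4, the catalyst choosing the aldehyde face and so setting the 5S carbinol, which becomes C1 and later controls the absolute configuration of the bicycle.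

Step 3
Reactants: 5 methyl (2E,5S)-5-hydroxy-3,7-dimethylocta-2,6-dienoate
Product: 6 methyl (2E,5S)-5-[(tert-butyldimethylsilyl)oxy]-3,7-dimethylocta-2,6-dienoate
Conditions: TBSCl, imidazole, DMF, rt
Reagents that add atoms: tert-butyldimethylsilyl chloride, CC(C)(C)[Si](C)(C)Cl
Why: Silyl ether formation (O-silylation) on the only hydroxyl keeps the future C1 oxygen inert towards SeO2, the acetylide and the ketene-forming conditions.

Step 4
Reactants: 6 methyl (2E,5S)-5-[(tert-butyldimethylsilyl)oxy]-3,7-dimethylocta-2,6-dienoate
Product: 8 methyl (2E,5S,6E)-5-[(tert-butyldimethylsilyl)oxy]-3,7-dimethyl-8-oxoocta-2,6-dienoate, via allylic alcohol 7 (not isolated)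
Conditions: SeO2 (30 mol %), t-BuOOH, salicylic acid (10 mol %), CH2Cl2, rt; crude product, MnO2, CH2Cl2, rt
Reagents that add atoms: selenium dioxide, O=[Se]=O (oxygen carrier); tert-butyl hydroperoxide, CC(C)(C)OO (terminal oxidant)
Why: SeO2 allylic oxidation (ene reaction, then [2,3]-sigmatropic shift) attacks the electron-rich C6=C7 alkene, not the enoate, at the methyl trans to the chain, and MnO2 oxidation of the allylic alcohol so formed should give the E enal, whose geometry later places the C10 methyl syn to the C1–C3 bridge.

Step 5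
Reactants: 8 methyl (2E,5S,6E)-5-[(tert-butyldimethylsilyl)oxy]-3,7-dimethyl-8-oxoocta-2,6-dienoate; 9 (triisopropylsilyl)acetylene
Product: 11 methyl (2E,5S,6E)-5-[(tert-butyldimethylsilyl)oxy]-8-hydroxy-3,7-dimethyl-10-(triisopropylsilyl)deca-2,6-dien-9-ynoate (both C8 epimers), via lithium acetylide 10 (not isolated)
Conditions: 9, n-BuLi, THF, −78 °C; then 8, −78 °C; aq. NH4Cl
Reagents that add atoms: none
Why: 1,2-Addition of the lithium acetylide to the aldehyde, which at −78 °C is far more electrophilic than the β,β-disubstituted enoate, should give the propargylic alcohol that carries C9, C8 and C7, the new carbinol centre being left uncontrolled because it is oxidised in step 11.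

Step 6
Reactants: 11 propargylic alcohol
Product: 12 methyl (2E,5S,6E)-5,8-bis[(tert-butyldimethylsilyl)oxy]-3,7-dimethyl-10-(triisopropylsilyl)deca-2,6-dien-9-ynoate
Conditions: TBSOTf, 2,6-lutidine, CH2Cl2, −78 to 0 °C
Reagents that add atoms: tert-butyldimethylsilyl trifluoromethanesulfonate, CC(C)(C)[Si](C)(C)OS(=O)(=O)C(F)(F)F
Why: Silyl ether formation with the silyl triflate protects the hindered propargylic alcohol so that no free hydroxyl can add to the ketene in step 8.

Step 7
Reactants: 12 bis-silyl ether ester
Product: 13 (2E,5S,6E)-5,8-bis[(tert-butyldimethylsilyl)oxy]-3,7-dimethyl-10-(triisopropylsilyl)deca-2,6-dien-9-ynoic acid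
Conditions: LiOH, THF/MeOH/H2O, 45 °C; 1 M HCl to pH 4 at 0 °C
Reagents that add atoms: lithium hydroxide (aqueous), [Li+].[OH-]
Why: Saponification of the methyl ester should free the acid while the secondary TBS ethers and the alkynyl TIPS group (chosen because an alkynyl TMS group would be lost here) survive aqueous base.

Step 8
Reactants: 13 dienynoic acid
Product: 16 cyclobutanone (bicyclo[3.1.1]heptan-6-one core: C5 ketone, C3 exocyclic methylene, C1 OTBS on the side of the C5 bridge, C10 methyl syn to the C1–C3 bridge, C10 side chain CH(OTBS)C≡C–TIPS), via acid chloride 14 (not isolated), via vinylketene 15 (not isolated)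
Conditions: 1-chloro-N,N,2-trimethylprop-1-en-1-amine, CH2Cl2, 0 °C to rt; concentrate; slow addition to Et3N in toluene, 110 °C
Reagents that add atoms: 1-chloro-N,N,2-trimethylprop-1-en-1-amine, CC(C)=C(Cl)N(C)C (chlorine of 14 only; no reagent atom stays in 16)
Why: The enoyl chloride is dehydrochlorinated at the γ-methyl to a vinylketene, which should undergo intramolecular ketene–alkene [2+2] cycloaddition in the bridged sense (ketene carbon, the future C5, to C11 and its α-carbon C4 to the more substituted C10), suprafacially on the E alkene so that the C10 methyl ends syn to the C1–C3 bridge, and on the alkene face that keeps the C1–H bond eclipsed with the alkene (1,3-allylic strain with the cis methyl), so that the 5S centre fixes C4, C10 and C11.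

Step 9
Reactants: 16 cyclobutanone
Product: 17 isopropylidene compound (C5=C(CH3)2 in place of the C5 ketone of 16)
Conditions: i-PrPPh3I, n-BuLi, THF, 0 °C; then 16, 0 to 60 °C
Reagents that add atoms: isopropyltriphenylphosphonium iodide, CC(C)[P+](c1ccccc1)(c1ccccc1)c1ccccc1.[I-]
Why: Wittig olefination of the strained cyclobutanone, which has only bridgehead α-hydrogens and so cannot enolise under the basic ylide, should install the C5=C6 isopropylidene group before any other carbonyl group is present.

Step 10
Reactants: 17 isopropylidene compound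
Product: 18 diol with terminal alkyne (C1 hydroxyl, C10 side chain CH(OH)C≡CH)
Conditions: TBAF, THF, 0 °C to rt
Reagents that add atoms: none
Why: Fluoride-mediated desilylation should remove both TBS ethers and the alkynyl TIPS group in one operation, the molecule holding no base-sensitive group at this stage.

Step 11
Reactants: 18 diol
Product: 19 2-methylidene-7-methyl-6-(propan-2-ylidene)-7-propynoylbicyclo[3.1.1]heptan-4-one (C1 ketone, exocyclic C3 methylene, C9 ynone)
Conditions: Dess–Martin periodinane, NaHCO3, CH2Cl2, 0 °C to rt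
Reagents that add atoms: none
Why: Dess–Martin oxidation of both secondary alcohols should give the ynone and the C1 ketone under neutral conditions and removes the uncontrolled carbinol centre, so that 19 is a single stereoisomer.

Step 12
Reactants: 19 ketone–ynone; 20 4-methoxybenzyl alcohol
Product: 22 7-[(2E)-3-(4-methoxybenzyloxy)prop-2-enoyl]-4,7-dimethyl-6-(propan-2-ylidene)bicyclo[3.1.1]hept-3-en-2-one, via deconjugated enone 21 (not isolated)
Conditions: 20, PMe3 (10 mol %), CH2Cl2, 0 °C to rt; then DBU (10 mol %), rt
Reagents that add atoms: none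
Why: Phosphine-catalysed conjugate addition of the alcohol to the terminal ynone (oxa-Michael addition) should give the E β-alkoxy enone, and base-catalysed isomerisation of the β,γ-unsaturated ketone then moves the exocyclic alkene into conjugation with C1, which also removes the only other alkene that would readily accept a hydrogen atom in step 13.

Step 13
Reactants: 22 isopropylidene bicyclic β-alkoxy enone
Product: 23 7-(4-methoxybenzyloxy)longipin-2-ene-1,9-dione
Conditions: Fe(acac)3 (30 mol %), PhSiH3 (3 equiv), EtOH/ethylene glycol 5:1, degassed, 40 °C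
Reagents that add atoms: none
Why: An iron hydride formed from Fe(acac)3 and PhSiH3 transfers a hydrogen atom to the electron-rich tetrasubstituted C5=C6 alkene (the two enone alkenes are electron-poor and much slower), H going to C5 because that leaves the acyclic tertiary radical at C6 and not a strained cyclobutyl radical; the C6 radical adds to C7 of the β-alkoxy enone and the C8 α-keto radical is reduced and protonated, the closest known reaction type being the iron-hydride-initiated reductive alkene–enone coupling (HAT-initiated Giese reaction) that joins quaternary carbons. The seven-membered ring closes in the 7-endo-trig mode, with the s-trans enone curled back so that C7 lies under C6. C5 is set by hydrogen delivery from the face turned to the C1–C3 bridge, the other face being covered by the C10 acyl chain that is 1,3-cis to it, and this leaves C6 on the acceptor side. C7 is set by which face of the E enol ether meets C6, that is, whether the enone swings below C11 or below C4; the core is nearly symmetric in this respect, only a modest preference for 23 is expected (its closure turns the C9 carbonyl away from the C1 carbonyl), and the 7-epimer is to be removed by chromatography. The selectivity the step needs above all is ring closure ahead of β-scission of the C6 radical, a cyclobutylcarbinyl radical whose ring opening would give an α-keto radical at C11; what the substrate offers against this is that radical and acceptor are held 1,3-cis on the four-membered ring, so that closure costs the freezing of two rotors only.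

Step 14
Reactants: 23 tricyclic PMB ether
Product: 24 7-hydroxylongipin-2-ene-1,9-dione
Conditions: DDQ, CH2Cl2/pH 7 buffer, 0 °C
Reagents that add atoms: none
Why: Oxidative cleavage of the 4-methoxybenzyl ether with DDQ (benzylic hydride abstraction, hydrolysis of the oxocarbenium ion) should free the C7 hydroxyl under neutral conditions that spare the β-hydroxy ketone from elimination and retro-aldol cleavage.

Step 15
Reactants: 24 β-hydroxy ketone
Product: 25 7,9-dihydroxylongipin-2-en-1-one (7,9-trans)
Conditions: Me4NBH(OAc)3, MeCN/AcOH, −35 °C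
Reagents that add atoms: none
Why: Evans–Saksena reduction, in which the C7 hydroxyl binds the triacetoxyborohydride and delivers hydride within the molecule to the face of the C9 carbonyl on which the C7 oxygen lies, should give the 7,9-trans (anti) diol and leave the C1 enone, which has no directing hydroxyl, untouched.

Step 16
Reactants: 25 diol; 26 3-methylbutanoic anhydride
Product: 27 7-hydroxy-9-(3-methylbutanoyloxy)longipin-2-en-1-one
Conditions: 26 (1.05 equiv), Et3N, DMAP (5 mol %), CH2Cl2, −40 to −20 °C
Reagents that add atoms: none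
Why: DMAP-catalysed acylation with a slight excess of anhydride at low temperature should esterify the C9 hydroxyl selectively, because it is flanked by the tied-back cyclobutane carbon C10 whereas the C7 hydroxyl is gauche to both methyl groups on C6.

Step 17
Reactants: 27 mono-isovalerate; 28 angelic acid ((Z)-2-methylbut-2-enoic acid)
Product: 30 target CNP0240547.2 (7-angeloyloxy-9-isovaleroyloxylongipin-2-en-1-one), via mixed anhydride 29 (not isolated)
Conditions: 28, 2,4,6-trichlorobenzoyl chloride, Et3N, toluene, rt; then 27, toluene, 80 °C (no DMAP)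
Reagents that add atoms: 2,4,6-trichlorobenzoyl chloride, O=C(Cl)c1c(Cl)cc(Cl)cc1Cl (aroyl group of 29 only; no reagent atom stays in 30)
Why: Yamaguchi esterification through the mixed anhydride, run without DMAP, should acylate the hindered C7 hydroxyl without isomerising the Z angelate to the E tiglate.

Compound list
1 | methyl 3-methylbut-2-enoate | COC(=O)C=C(C)C | starting material
2 | lithium dienolate of 1 | C=C(C)C=C([O-])OC.[Li+] | intermediate
3 | tert-butyl[(1-methoxy-3-methylbuta-1,3-dien-1-yl)oxy]dimethylsilane (E/Z mixture) | C=C(C)C=C(OC)O[Si](C)(C)C(C)(C)C | intermediate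
4 | 3-methylbut-2-enal | CC(C)=CC=O | starting material
5 | methyl (2E,5S)-5-hydroxy-3,7-dimethylocta-2,6-dienoate | COC(=O)/C=C(C)/C[C@H](O)C=C(C)C | intermediate
6 | methyl (2E,5S)-5-[(tert-butyldimethylsilyl)oxy]-3,7-dimethylocta-2,6-dienoate | COC(=O)/C=C(C)/C[C@H](O[Si](C)(C)C(C)(C)C)C=C(C)C | intermediate
7 | methyl (2E,5S,6E)-5-[(tert-butyldimethylsilyl)oxy]-8-hydroxy-3,7-dimethylocta-2,6-dienoate | COC(=O)/C=C(C)/C[C@H](O[Si](C)(C)C(C)(C)C)/C=C(\C)CO | intermediate
8 | methyl (2E,5S,6E)-5-[(tert-butyldimethylsilyl)oxy]-3,7-dimethyl-8-oxoocta-2,6-dienoate | COC(=O)/C=C(C)/C[C@H](O[Si](C)(C)C(C)(C)C)/C=C(\C)C=O | intermediate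
9 | (triisopropylsilyl)acetylene | C#C[Si](C(C)C)(C(C)C)C(C)C | starting material
10 | lithium (triisopropylsilyl)acetylide | [Li+].[C-]#C[Si](C(C)C)(C(C)C)C(C)C | intermediate
11 | methyl (2E,5S,6E)-5-[(tert-butyldimethylsilyl)oxy]-8-hydroxy-3,7-dimethyl-10-(triisopropylsilyl)deca-2,6-dien-9-ynoate (C8 epimers) | COC(=O)/C=C(C)/C[C@H](O[Si](C)(C)C(C)(C)C)/C=C(\C)C(O)C#C[Si](C(C)C)(C(C)C)C(C)C | intermediate
12 | methyl (2E,5S,6E)-5,8-bis[(tert-butyldimethylsilyl)oxy]-3,7-dimethyl-10-(triisopropylsilyl)deca-2,6-dien-9-ynoate (C8 epimers) | COC(=O)/C=C(C)/C[C@H](O[Si](C)(C)C(C)(C)C)/C=C(\C)C(O[Si](C)(C)C(C)(C)C)C#C[Si](C(C)C)(C(C)C)C(C)C | intermediate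
13 | (2E,5S,6E)-5,8-bis[(tert-butyldimethylsilyl)oxy]-3,7-dimethyl-10-(triisopropylsilyl)deca-2,6-dien-9-ynoic acid (C8 epimers) | OC(=O)/C=C(C)/C[C@H](O[Si](C)(C)C(C)(C)C)/C=C(\C)C(O[Si](C)(C)C(C)(C)C)C#C[Si](C(C)C)(C(C)C)C(C)C | intermediate
14 | acid chloride of 13 | ClC(=O)/C=C(C)/C[C@H](O[Si](C)(C)C(C)(C)C)/C=C(\C)C(O[Si](C)(C)C(C)(C)C)C#C[Si](C(C)C)(C(C)C)C(C)C | intermediate
15 | vinylketene, (5S,6E)-5,8-bis[(tert-butyldimethylsilyl)oxy]-7-methyl-3-methylidene-10-(triisopropylsilyl)deca-1,6-dien-9-yn-1-one | O=C=CC(=C)C[C@H](O[Si](C)(C)C(C)(C)C)/C=C(\C)C(O[Si](C)(C)C(C)(C)C)C#C[Si](C(C)C)(C(C)C)C(C)C | intermediate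
16 | cyclobutanone: 4-[(tert-butyldimethylsilyl)oxy]-7-methyl-2-methylidene-7-[1-[(tert-butyldimethylsilyl)oxy]-3-(triisopropylsilyl)prop-2-yn-1-yl]bicyclo[3.1.1]heptan-6-one, 7-methyl syn to the C2–C4 bridge, 4-silyloxy group on the side of the carbonyl bridge (side-chain carbinol epimers) | CC(C)[Si](C(C)C)(C(C)C)C#CC(O[Si](C)(C)C(C)(C)C)[C@@]1(C)[C@H]2C(=O)[C@@H]1C(=C)C[C@@H]2O[Si](C)(C)C(C)(C)C | intermediate
17 | 6-(propan-2-ylidene) analogue of 16 | CC(C)[Si](C(C)C)(C(C)C)C#CC(O[Si](C)(C)C(C)(C)C)[C@@]1(C)[C@H]2C(=C(C)C)[C@@H]1C(=C)C[C@@H]2O[Si](C)(C)C(C)(C)C | intermediate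
18 | diol: 7-(1-hydroxyprop-2-yn-1-yl)-7-methyl-2-methylidene-6-(propan-2-ylidene)bicyclo[3.1.1]heptan-4-ol (side-chain carbinol epimers) | C#CC(O)[C@@]1(C)[C@H]2C(=C(C)C)[C@@H]1C(=C)C[C@@H]2O | intermediate
19 | 7-methyl-2-methylidene-6-(propan-2-ylidene)-7-propynoylbicyclo[3.1.1]heptan-4-one | C#CC(=O)[C@@]1(C)[C@H]2C(=C(C)C)[C@@H]1C(=C)CC2=O | intermediate
20 | 4-methoxybenzyl alcohol | COc1ccc(CO)cc1 | starting material
21 | deconjugated enone: 7-[(2E)-3-(4-methoxybenzyloxy)prop-2-enoyl]-7-methyl-2-methylidene-6-(propan-2-ylidene)bicyclo[3.1.1]heptan-4-one | COc1ccc(CO/C=C/C(=O)[C@@]2(C)[C@H]3C(=C(C)C)[C@@H]2C(=C)CC3=O)cc1 | intermediate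
22 | 7-[(2E)-3-(4-methoxybenzyloxy)prop-2-enoyl]-4,7-dimethyl-6-(propan-2-ylidene)bicyclo[3.1.1]hept-3-en-2-one | CC(C)=C1[C@@H]2C(C)=CC(=O)[C@H]1[C@]2(C)C(=O)/C=C/OCc3ccc(OC)cc3 | intermediate
23 | 7-(4-methoxybenzyloxy)longipin-2-ene-1,9-dione | COc1ccc(CO[C@@H]2CC(=O)[C@@]3(C)[C@@H]4C(=O)C=C(C)[C@H]3[C@@H]4C2(C)C)cc1 | intermediate
24 | 7-hydroxylongipin-2-ene-1,9-dione | O[C@@H]1CC(=O)[C@@]2(C)[C@@H]3C(=O)C=C(C)[C@H]2[C@@H]3C1(C)C | intermediate
25 | 7,9-dihydroxylongipin-2-en-1-one (7,9-trans) | O[C@@H]1C[C@@H](O)[C@@]2(C)[C@@H]3C(=O)C=C(C)[C@H]2[C@@H]3C1(C)C | intermediate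
26 | 3-methylbutanoic anhydride | CC(C)CC(=O)OC(=O)CC(C)C | starting material
27 | 7-hydroxy-9-(3-methylbutanoyloxy)longipin-2-en-1-one | O[C@@H]1C[C@@H](OC(=O)CC(C)C)[C@@]2(C)[C@@H]3C(=O)C=C(C)[C@H]2[C@@H]3C1(C)C | intermediate
28 | angelic acid, (Z)-2-methylbut-2-enoic acid | C/C=C(/C)C(=O)O | starting material
29 | angelic 2,4,6-trichlorobenzoic anhydride | C/C=C(/C)C(=O)OC(=O)c1c(Cl)cc(Cl)cc1Cl | intermediate
30 | CNP0240547.2, 7-angeloyloxy-9-(3-methylbutanoyloxy)longipin-2-en-1-one | C/C=C(/C)C(=O)O[C@@H]1C[C@@H](OC(=O)CC(C)C)[C@@]2(C)[C@@H]3C(=O)C=C(C)[C@H]2[C@@H]3C1(C)C | target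

Total step count: 17. Longest linear sequence: 17 steps (1 to 30).

Steps most likely to fail

Step 13. The tertiary radical at C6 is a cyclobutylcarbinyl radical. Its β-scission (opening of the four-membered ring to an α-keto radical at C11) or its simple reduction may outrun the slow 7-endo addition to the hindered, oxygen-substituted C7, and face selection at C7 may be poor. The fallback runs from 19 back to 24. The exocyclic alkene of 19 is first moved into conjugation with i-Pr2NEt in CH2Cl2 to give the conjugated ynone F1. Under the conditions of step 13 the C6 radical should then add to the unhindered terminal alkyne carbon C7 (7-endo-dig, a faster capture than addition to the alkoxy-substituted alkene carbon), and reduction of the vinyl radical gives the cycloheptenone F2. Conjugate borylation of its disubstituted C7=C8 enone (CuCl, NaOt-Bu, a chiral bisphosphine such as QuinoxP* in the enantiomer that gives the C7 configuration of 24, B2pin2, MeOH, THF; the trisubstituted C2=C3 enone is far slower) gives the boronate F3, which is oxidised without isolation (NaBO3·4H2O, with retention) to 24. C7 is then set by the catalyst and no longer by the ring closure. This shortens the life of the C6 radical but does not remove it.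

Step 9. Attack of the bulky tertiary ylide on a carbonyl that is shielded by the C1 silyl ether on one face and by the C10 side chain on the other may be too slow, so that the ylide decomposes or opens the strained ketone. The fallback runs from 16 back to 17. 2-Lithio-2-(methylselanyl)propane (from 2,2-bis(methylselanyl)propane and n-BuLi, THF, −78 °C), a small and very nucleophilic carbanion, adds to 16 to give the β-hydroxy selenide F4. SOCl2 and Et3N (CH2Cl2, 0 °C) then remove hydroxyl and selenium together (reductive elimination through the seleniranium ion); because the bridgeheads cannot carry a double bond, this can only give the exocyclic alkene 17.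

Step 16. Acylation may take place at the C7 hydroxyl or at both hydroxyls instead of at C9 alone. The fallback runs from 24 back to 27 and replaces steps 15 and 16. Evans–Tishchenko reduction of 24 with pent-4-enal and SmI2 (cat., THF, −10 °C) reduces C9 with the same anti sense and leaves the acyl group on the C7 oxygen, giving the 7-pent-4-enoate F5 with a free C9 hydroxyl. This only hydroxyl is acylated with 26 (Et3N, DMAP, CH2Cl2) to the mixed diester F6. I2 in aqueous THF removes the pentenoate by iodolactonisation and leaves the isovalerate, giving 27.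

Further compounds
F1 | step 13 | 4,7-dimethyl-6-(propan-2-ylidene)-7-propynoylbicyclo[3.1.1]hept-3-en-2-one | C#CC(=O)[C@@]1(C)[C@H]2C(=C(C)C)[C@@H]1C(C)=CC2=O
F2 | step 13 | longipina-2,7-diene-1,9-dione | C1=CC(=O)[C@@]2(C)[C@@H]3C(=O)C=C(C)[C@H]2[C@@H]3C1(C)C
F3 | step 13 | 7-(4,4,5,5-tetramethyl-1,3,2-dioxaborolan-2-yl)longipin-2-ene-1,9-dione | CC1(C)OB(OC1(C)C)[C@@H]2CC(=O)[C@@]3(C)[C@@H]4C(=O)C=C(C)[C@H]3[C@@H]4C2(C)C
F4 | step 9 | β-hydroxy selenide of 16 (C5 carries OH and C(CH3)2SeCH3; C5 configuration immaterial) | CC(C)[Si](C(C)C)(C(C)C)C#CC(O[Si](C)(C)C(C)(C)C)[C@@]1(C)[C@H]2C(O)(C(C)(C)[Se]C)[C@@H]1C(=C)C[C@@H]2O[Si](C)(C)C(C)(C)C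
F5 | step 16 | 9-hydroxy-7-(pent-4-enoyloxy)longipin-2-en-1-one | C=CCCC(=O)O[C@@H]1C[C@@H](O)[C@@]2(C)[C@@H]3C(=O)C=C(C)[C@H]2[C@@H]3C1(C)C
F6 | step 16 | 9-(3-methylbutanoyloxy)-7-(pent-4-enoyloxy)longipin-2-en-1-one | C=CCCC(=O)O[C@@H]1C[C@@H](OC(=O)CC(C)C)[C@@]2(C)[C@@H]3C(=O)C=C(C)[C@H]2[C@@H]3C1(C)C
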